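## Structural features

The target is a flavanone. Ring A is a phloroglucinol ring with free hydroxyls at C5 and C7, fused through C4a and C8a to the dihydropyranone ring C (O1, C2, C3, C4=O), and ring B is attached at C2. Ring B carries three neighbouring substituents: a 4'-methoxy group flanked by a prenyl chain at C5' and an (E)-3-hydroxy-3-methylbut-1-enyl chain at C3'. C2 is the only stereocentre (S) and has no stereogenic neighbour. It is benzylic, bears the aryl ether oxygen O1 and lies β to the C4 carbonyl, so enolisation at C3 can expel O1 (ring-opened chalcone) and erase the configuration. The fragile groups are the tertiary allylic, styrene-type alcohol (ionisation, solvolysis or dehydration in acid), the prenyl alkene (acid and electrophiles), the free phenols and the β-aryloxy ketone (base and strong acid). The real difficulty is not the carbon skeleton. It is to make the C2–O1 bond in one configuration and to keep it through ring closure, side-chain installation and the final unmasking. The key step uses the fact that C3 is a plain CH2 between C4 and C2. The C3–C4 bond can therefore be made as the C3=C4 double bond of a cyclic silyl enol ether, from a vinyl group on C2 and a 1-silyloxyvinyl group on C4a of ring A, with no bond at C2 made or broken and no carbonyl present.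

## Logic of the disconnections

19 to 18: no skeletal bond is cut, only three Si–O bonds. The C4 ketone is kept as its silyl enol ether and the two ring A phenols as triisopropylsilyl ethers until the last step. The reason is that fluoride buffered with acetic acid unmasks all three near neutrality, whereas acetal protection would need hot mineral acid, which the tertiary allylic alcohol and the prenyl group would not tolerate. The gain is an endgame without acid. The demand is that the enolate freed at C4 is protonated faster than it expels O1.

18 to 16 and 17: the aryl–alkenyl bond at C3' is cut (Heck). The acid-labile side chain arrives late, and the bromine is an inert placeholder through all earlier steps. Coupling on the enol ether, not on the free flavanone, means ring C has no carbonyl while base and heat are applied, so C2 cannot open. The demand is a zerovalent palladium catalyst that inserts into a hindered, electron-rich aryl bromide under mild, aprotic conditions.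

16 to 15: the C3=C4 bond is cut (ring-closing metathesis). This removes ring C and leaves an open-chain aryl allyl ether whose only stereocentre is a carbinol carbon. The demand is that only the vinyl group and the 1-silyloxyvinyl group react, and that the allylic double bond does not migrate.

15 to 14: the enol O–Si bond is cut. The metathesis partner on ring A is simply the enol form of a methyl ketone. The demand is enolisation without acid, because the C–O bond at the stereocentre is benzylic and allylic.

14 to 10 and 12 (through 13): the C2–O1 bond is cut. This is the one step that creates chirality, an iridium-catalysed allylic etherification in which the ligand, not the substrate, sets the configuration. It splits the molecule into a ring B carbonate and a ring A phenol of similar size. The demand is branched regioselectivity and a chelated ortho-acyl aryloxide that is still nucleophilic enough.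

12 to 11: two O–Si bonds are cut. The hydrogen bond of the last ortho hydroxyl to the ketone should make bis-silylation selective, so the nucleophilic oxygen needs no separate differentiation.

10 to 9, 8 and 7: the carbonate C–O bond, the ester oxidation level and the Cα=Cβ bond are removed in turn (acylation, hydride reduction, Horner–Wadsworth–Emmons). The linear (E) carbonate is preferred to the shorter branched racemic carbonate, because a branched racemic ester can pass part of its configuration to the product. The cost is one extra step, accepted for a reliable enantioselectivity.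

7 to 5 and 6: the prenyl C=C bond is cut (cross-metathesis). The trisubstituted alkene is made from an allyl group, which is easy to place on the ring. The demand is complete conversion of allyl into prenyl, because a leftover terminal alkene would interfere in the key step.

5 to 4, 2 and 1 (through 3): the O–CH3 bond, the ring C–allyl bond and the O–allyl bond are cut (methylation, Claisen rearrangement, allylation). The bromine of 1 blocks one ortho position, so the rearrangement has a single outcome, and the same bromine later serves the Heck reaction.

## Other disconnections considered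

Alternative 1: The cut is C4–C4a, so the acyl carbon closes ring C onto ring A. In the forward step the (S)-3-aryloxy-3-arylpropanoic acid A1, with a symmetric 3,5-bis(silyloxy)phenoxy group, is activated with trifluoroacetic anhydride and acylates the ring carbon ortho to O1 to give flavanone A2.
- In favour: the two ortho positions of the phloroglucinol ring are equivalent, so there is no regiochemical question. The ring is very nucleophilic. No carbon is discarded and no ruthenium is needed. The aryloxide that would form C2–O1 has no ortho acyl group and is a better nucleophile than 13. On these points the alternative is the better plan.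
- Against: the activated acyl group sits β to a benzylic aryl ether, so loss of the aryloxide and reclosure can erode C2. A2 is a flavanone formed in acid, where ring opening is again possible. The prenyl alkene would not tolerate the acylating medium, which is why A2 carries allyl and the cross-metathesis must follow on a racemisable ketone. The acid oxidation level must be reached by two or three redox steps, and a hydroboration could not tell the allyl group from a vinyl group.
- Comparison: on structure the plans are equal, since both rest on the unsubstituted C3 and an unambiguous ring A. On mechanism the chosen plan closes ring C under neutral conditions with no carbonyl, which is safer for C2. On step economy the alternative is about two steps longer.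

Alternative 2: The cut is C4a–C5, so ring A is built last. In the forward step Mg(OMe)2 in methanol turns the dihydropyranone ketoester A3 into an extended enolate whose C4a attacks the ester carbon, and enolisation gives the free 5,7-diphenol A4.
- In favour: the step is biomimetic and ring A needs no protecting group at all, so A4 would be only a Heck reaction away from 19. On protecting-group economy the alternative is clearly better. The stereocentre of A3 could come from a catalytic asymmetric hetero-Diels–Alder reaction of the aldehyde 7, which equals the chosen plan in using one catalytic asymmetric step.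
- Against: in A3 the C2–O1 bond is β to a vinylogous ester carbonyl, and methoxide can open or add to the ring, with loss of configuration. The most acidic carbon of A3 is the methylene between ketone and ester, whose aldol attack on the C4 carbonyl is a competing cyclisation mode. A4 itself is a flavanone left in base. The triketide chain of A3 needs several steps.
- Comparison: on structure the alternative handles the phloroglucinol pattern elegantly. On mechanism it is base-mediated throughout, where the chosen plan is neutral. On step economy the two are about equal, with the Heck step still to be run on the free flavanone.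

Alternative 3: The cut is O1–C8a. In the forward step the 1,3-diol A5 is treated with Pd(OAc)2, a bulky di-tert-butylbiarylphosphine and Cs2CO3, and its C2 hydroxyl couples with the ring A bromide to give the flavan-4-ol A6.
- In favour: C2 is made as a carbinol by reliable carbonyl chemistry and its C–O bond is not broken in the ring closure. There is no C4 carbonyl during closure, which equals the chosen plan in configurational safety. The choice between the two hydroxyls is built in, because the C4 hydroxyl could only form a four-membered ring. No carbon is discarded.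
- Against: ring B cannot carry a bromide, so the side chain with its tertiary allylic alcohol must be complete and must survive hot Cs2CO3. The palladium alkoxide of a secondary benzylic alcohol can undergo β-hydride elimination. The ring A bromide is electron-rich and ortho-substituted, so oxidative addition is slow. The aryl silyl ethers meet hot carbonate. The C4 carbinol centre has to be created and then destroyed by oxidation.
- Comparison: on structure it is equal in leaving C2 untouched at closure. On mechanism it is harsher (base, heat, a competing β-hydride path). On step economy it is longer by the extra redox steps and by an unnecessary second stereocentre.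

Key step: step 11

Remarks on the chemistry:
- The (1S) centre of the open-chain ethers 14 and 15 and the (2S) centre of 16, 18 and 19 are the same spatial arrangement (priorities O > aryl > vinyl or C3), so no configuration needs correcting along the way.
- Assumption: the (Sa,S,S) antipode of the phosphoramidite is taken to give the (S) ether from an (E)-3-arylallyl carbonate; if the sense proves opposite, the (Ra,R,R) antipode is used with no other change.
- Commercial 11 is a monohydrate and is dried azeotropically before use.

## Route

Step 1
Reactants: 1 3-bromo-4-hydroxybenzaldehyde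
Product: 2 3-bromo-4-(prop-2-enoxy)benzaldehyde
Conditions: allyl bromide, K2CO3, DMF, rt
Reagents that add atoms: allyl bromide, C=CCBr
Why: Williamson ether synthesis; the phenol, acidified by the para-formyl and ortho-bromo groups, is deprotonated by K2CO3 and the phenoxide displaces bromide at oxygen (SN2).

Step 2
Reactants: 2 3-bromo-4-(prop-2-enoxy)benzaldehyde
Product: 4 3-bromo-4-hydroxy-5-(prop-2-enyl)benzaldehyde, via 6-allylcyclohexa-2,4-dienone 3 (not isolated)
Conditions: N,N-diethylaniline, 190 °C, argon
Reagents that add atoms: none
Why: Aromatic Claisen rearrangement; the concerted [3,3] shift delivers the allyl group to the only free ortho carbon (the other carries bromine) and dienone 3 re-aromatises by tautomerisation.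

Step 3
Reactants: 4 3-bromo-4-hydroxy-5-(prop-2-enyl)benzaldehyde
Product: 5 3-bromo-4-methoxy-5-(prop-2-enyl)benzaldehyde
Conditions: MeI, K2CO3, DMF, rt
Reagents that add atoms: iodomethane, CI
Why: Williamson O-methylation; the phenoxide is flanked by bromine and allyl but iodomethane is small, and the aldehyde has no enolisable hydrogen.

Step 4
Reactants: 5 3-bromo-4-methoxy-5-(prop-2-enyl)benzaldehyde; 6 2-methylbut-2-ene (large excess, co-solvent)
Product: 7 3-bromo-4-methoxy-5-(3-methylbut-2-enyl)benzaldehyde
Conditions: second-generation Grubbs catalyst RuCl2(=CHPh)(PCy3)(H2IMes) (2 mol%), CH2Cl2, 35–40 °C, sealed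
Reagents that add atoms: none
Why: Olefin cross-metathesis; the terminal CH2 is exchanged for the isopropylidene unit of 6 and propene escapes, while any crotyl product re-enters the cycle and the trisubstituted prenyl alkene, the least reactive alkene present, accumulates.

Step 5
Reactants: 7 3-bromo-4-methoxy-5-(3-methylbut-2-enyl)benzaldehyde
Product: 8 ethyl (E)-3-[3-bromo-4-methoxy-5-(3-methylbut-2-enyl)phenyl]prop-2-enoate
Conditions: (EtO)2P(O)CH2CO2Et, NaH, THF, 0 °C to rt
Reagents that add atoms: triethyl phosphonoacetate, CCOC(=O)CP(=O)(OCC)OCC
Why: Horner–Wadsworth–Emmons olefination; a stabilised phosphonate anion and an aromatic aldehyde give the (E)-cinnamate.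

Step 6
Reactants: 8 ethyl (E)-3-[3-bromo-4-methoxy-5-(3-methylbut-2-enyl)phenyl]prop-2-enoate
Product: 9 (E)-3-[3-bromo-4-methoxy-5-(3-methylbut-2-enyl)phenyl]prop-2-en-1-ol
Conditions: i-Bu2AlH (2.2 equiv), CH2Cl2, −78 to −40 °C; aq. potassium sodium tartrate
Reagents that add atoms: none
Why: 1,2-reduction of the conjugated ester by the electrophilic hydride at low temperature gives the (E)-allylic alcohol and leaves the C=C bonds and the aryl bromide alone.

Step 7
Reactants: 9 (E)-3-[3-bromo-4-methoxy-5-(3-methylbut-2-enyl)phenyl]prop-2-en-1-ol
Product: 10 (E)-3-[3-bromo-4-methoxy-5-(3-methylbut-2-enyl)phenyl]prop-2-enyl methyl carbonate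
Conditions: ClCO2Me, pyridine, CH2Cl2, 0 °C
Reagents that add atoms: methyl chloroformate, COC(=O)Cl
Why: Acylation of the primary allylic alcohol with pyridine as base; the linear (E) methyl carbonate is the standard substrate for the iridium chemistry of step 9.

Step 8
Reactants: 11 2',4',6'-trihydroxyacetophenone
Product: 12 1-[2-hydroxy-4,6-bis(triisopropylsilyloxy)phenyl]ethanone
Conditions: TIPSCl (2.1 equiv), imidazole, DMF, 0 °C to rt
Reagents that add atoms: chlorotriisopropylsilane, CC(C)[Si](Cl)(C(C)C)C(C)C
Why: Silylation of phenols; the 4-hydroxyl and one of the two equivalent ortho hydroxyls react, after which the last hydroxyl is held in a hydrogen bond to the ketone, so the reaction should stop at the bis-silyl ether. TIPS is chosen for its resistance to aryloxide and amine bases in later steps.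

Step 9
Reactants: 10 (E)-3-[3-bromo-4-methoxy-5-(3-methylbut-2-enyl)phenyl]prop-2-enyl methyl carbonate; 12 1-[2-hydroxy-4,6-bis(triisopropylsilyloxy)phenyl]ethanone
Product: 14 1-[2-{(1S)-1-[3-bromo-4-methoxy-5-(3-methylbut-2-enyl)phenyl]prop-2-enoxy}-4,6-bis(triisopropylsilyloxy)phenyl]ethanone, via lithium aryloxide 13 (not isolated)
Conditions: 12 (1.3 equiv), LiN(SiMe3)2 (1.25 equiv), THF, 0 °C; then 10, [Ir(cod)Cl]2 (2 mol%), (Sa,S,S)-O,O'-(1,1'-binaphthyl-2,2'-diyl) N,N-bis(1-phenylethyl)phosphoramidite (4 mol%, pre-activated with n-PrNH2), THF, rt to 40 °C
Reagents that add atoms: none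
Why: Iridium-catalysed asymmetric allylic etherification; the cyclometalated monovalent iridium complex ionises the carbonate to an allyl complex of trivalent iridium, and the aryloxide attacks from outside at the aryl-substituted terminus, which gives the branched ether. The chiral ligand exposes one face of the allyl ligand, so the (Sa,S,S) antipode should set the (S) configuration at the future C2.

Step 10
Reactants: 14 1-[2-{(1S)-1-[3-bromo-4-methoxy-5-(3-methylbut-2-enyl)phenyl]prop-2-enoxy}-4,6-bis(triisopropylsilyloxy)phenyl]ethanone
Product: 15 tert-butyl-{1-[2-{(1S)-1-[3-bromo-4-methoxy-5-(3-methylbut-2-enyl)phenyl]prop-2-enoxy}-4,6-bis(triisopropylsilyloxy)phenyl]ethenoxy}dimethylsilane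
Conditions: TBSOTf (1.5 equiv), Et3N (3 equiv), CH2Cl2, 0 °C to rt; cold aq. NaHCO3; Et3N-deactivated silica
Reagents that add atoms: tert-butyldimethylsilyl trifluoromethanesulfonate, CC(C)(C)[Si](C)(C)OS(=O)(=O)C(F)(F)F
Why: Soft enolisation; silylation of the carbonyl oxygen and deprotonation of the only enolisable position, the methyl group, give the 1-silyloxyvinyl arene, and excess amine keeps the medium non-acidic so the benzylic, allylic C–O bond at the stereocentre is not ionised.

Step 11
Reactants: 15 tert-butyl-{1-[2-{(1S)-1-[3-bromo-4-methoxy-5-(3-methylbut-2-enyl)phenyl]prop-2-enoxy}-4,6-bis(triisopropylsilyloxy)phenyl]ethenoxy}dimethylsilane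
Product: 16 (2S)-2-[3-bromo-4-methoxy-5-(3-methylbut-2-enyl)phenyl]-4-(tert-butyldimethylsilyloxy)-5,7-bis(triisopropylsilyloxy)-2H-chromene
Conditions: second-generation Grubbs catalyst RuCl2(=CHPh)(PCy3)(H2IMes) (5–10 mol%, in portions), 1,4-benzoquinone (10 mol%), toluene (0.005 M), 70 °C, argon sparge
Reagents that add atoms: none
Why: Ring-closing olefin metathesis of a silyl enol ether with a terminal alkene, a known route to cyclic silyl enol ethers and, from aryl allyl ethers, to 2H-chromenes. The ruthenium benzylidene first exchanges with the monosubstituted vinyl group on the carbinol carbon to put a ruthenium alkylidene at the future C3; this carbene adds across the 1,1-disubstituted enol ether to a ruthenacyclobutane whose cycloreversion forms C3=C4 and releases a ruthenium methylidene, with ethene as the only by-product. Ring C closes as a six-membered ring with an endocyclic, necessarily cis double bond, the two reacting carbons being held together by the aryl ether tether. No stereocentre is created; the (S) centre from step 9 is kept because no bond to C2 is made or broken and, without a C4 carbonyl, there is no path to a ring-opened chalcone. Selectivity among the alkenes comes from their substitution: the trisubstituted prenyl alkene is a poor metathesis partner and could only form a meta-bridged ring with the vinyl group, and the aryl bromide and silyl ethers are inert. High dilution and removal of ethene favour closure over dimerisation, and 1,4-benzoquinone suppresses ruthenium hydride species that would move the allylic double bond towards the ether oxygen.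

Step 12
Reactants: 16 (2S)-2-[3-bromo-4-methoxy-5-(3-methylbut-2-enyl)phenyl]-4-(tert-butyldimethylsilyloxy)-5,7-bis(triisopropylsilyloxy)-2H-chromene; 17 2-methylbut-3-en-2-ol (4 equiv)
Product: 18 (E)-4-{5-[(2S)-4-(tert-butyldimethylsilyloxy)-5,7-bis(triisopropylsilyloxy)-2H-chromen-2-yl]-2-methoxy-3-(3-methylbut-2-enyl)phenyl}-2-methylbut-3-en-2-ol
Conditions: Pd2(dba)3 (2.5 mol%), [HP(t-Bu)3]BF4 (6 mol%), Cy2NMe (2 equiv), 1,4-dioxane, 50 °C, argon
Reagents that add atoms: none
Why: Mizoroki–Heck reaction; zerovalent palladium bearing P(t-Bu)3 inserts into the aryl–bromine bond at mild temperature, the aryl group adds to the unsubstituted terminus of 17, and syn β-hydride elimination, possible only towards the benzylic carbon, gives the (E)-alkene. A zerovalent precatalyst, a hindered amine and an aprotic solvent spare the silyl enol ether (no palladium diacetate that could dehydrosilylate it) and the aryl silyl ethers, and C2 is safe because ring C still has no carbonyl.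

Step 13
Reactants: 18 (E)-4-{5-[(2S)-4-(tert-butyldimethylsilyloxy)-5,7-bis(triisopropylsilyloxy)-2H-chromen-2-yl]-2-methoxy-3-(3-methylbut-2-enyl)phenyl}-2-methylbut-3-en-2-ol
Product: 19 (2S)-5,7-dihydroxy-2-{3-[(E)-3-hydroxy-3-methylbut-1-enyl]-4-methoxy-5-(3-methylbut-2-enyl)phenyl}chroman-4-one
Conditions: Bu4NF (4 equiv), AcOH (4 equiv), THF, 0 °C to rt; pH 7 phosphate buffer
Reagents that add atoms: none
Why: Fluoride-induced desilylation; the two aryl silyl ethers give the phenols and the silyl enol ether gives the C4 enolate, which acetic acid protonates to the ketone. The buffer keeps the medium near neutral, so the tertiary allylic alcohol is not ionised and the new β-aryloxy ketone is not opened.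

## Compound list

1 | 3-bromo-4-hydroxybenzaldehyde | O=Cc1ccc(O)c(Br)c1 | starting material
2 | 3-bromo-4-(prop-2-enoxy)benzaldehyde | O=Cc1ccc(OCC=C)c(Br)c1 | intermediate
3 | 6-allyl-2-bromo-4-formylcyclohexa-2,4-dien-1-one (racemic) | O=CC1=CC(CC=C)C(=O)C(Br)=C1 | intermediate (not isolated)
4 | 3-bromo-4-hydroxy-5-(prop-2-enyl)benzaldehyde | O=Cc1cc(Br)c(O)c(CC=C)c1 | intermediate
5 | 3-bromo-4-methoxy-5-(prop-2-enyl)benzaldehyde | COc1c(Br)cc(C=O)cc1CC=C | intermediate
6 | 2-methylbut-2-ene | CC=C(C)C | starting material
7 | 3-bromo-4-methoxy-5-(3-methylbut-2-enyl)benzaldehyde | COc1c(Br)cc(C=O)cc1CC=C(C)C | intermediate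
8 | ethyl (E)-3-[3-bromo-4-methoxy-5-(3-methylbut-2-enyl)phenyl]prop-2-enoate | CCOC(=O)/C=C/c1cc(Br)c(OC)c(CC=C(C)C)c1 | intermediate
9 | (E)-3-[3-bromo-4-methoxy-5-(3-methylbut-2-enyl)phenyl]prop-2-en-1-ol | OC/C=C/c1cc(Br)c(OC)c(CC=C(C)C)c1 | intermediate
10 | (E)-3-[3-bromo-4-methoxy-5-(3-methylbut-2-enyl)phenyl]prop-2-enyl methyl carbonate | COC(=O)OC/C=C/c1cc(Br)c(OC)c(CC=C(C)C)c1 | intermediate
11 | 2',4',6'-trihydroxyacetophenone | CC(=O)c1c(O)cc(O)cc1O | starting material
12 | 1-[2-hydroxy-4,6-bis(triisopropylsilyloxy)phenyl]ethanone | CC(=O)c1c(O)cc(O[Si](C(C)C)(C(C)C)C(C)C)cc1O[Si](C(C)C)(C(C)C)C(C)C | intermediate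
13 | lithium 2-acetyl-3,5-bis(triisopropylsilyloxy)phenolate | [Li+].CC(=O)c1c([O-])cc(O[Si](C(C)C)(C(C)C)C(C)C)cc1O[Si](C(C)C)(C(C)C)C(C)C | intermediate (not isolated)
14 | 1-[2-{(1S)-1-[3-bromo-4-methoxy-5-(3-methylbut-2-enyl)phenyl]prop-2-enoxy}-4,6-bis(triisopropylsilyloxy)phenyl]ethanone | C=C[C@H](Oc1cc(O[Si](C(C)C)(C(C)C)C(C)C)cc(O[Si](C(C)C)(C(C)C)C(C)C)c1C(C)=O)c1cc(Br)c(OC)c(CC=C(C)C)c1 | intermediate
15 | tert-butyl-{1-[2-{(1S)-1-[3-bromo-4-methoxy-5-(3-methylbut-2-enyl)phenyl]prop-2-enoxy}-4,6-bis(triisopropylsilyloxy)phenyl]ethenoxy}dimethylsilane | C=C[C@H](Oc1cc(O[Si](C(C)C)(C(C)C)C(C)C)cc(O[Si](C(C)C)(C(C)C)C(C)C)c1C(=C)O[Si](C)(C)C(C)(C)C)c1cc(Br)c(OC)c(CC=C(C)C)c1 | intermediate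
16 | (2S)-2-[3-bromo-4-methoxy-5-(3-methylbut-2-enyl)phenyl]-4-(tert-butyldimethylsilyloxy)-5,7-bis(triisopropylsilyloxy)-2H-chromene | COc1c(Br)cc([C@@H]2C=C(O[Si](C)(C)C(C)(C)C)c3c(O[Si](C(C)C)(C(C)C)C(C)C)cc(O[Si](C(C)C)(C(C)C)C(C)C)cc3O2)cc1CC=C(C)C | intermediate
17 | 2-methylbut-3-en-2-ol | C=CC(C)(C)O | starting material
18 | (E)-4-{5-[(2S)-4-(tert-butyldimethylsilyloxy)-5,7-bis(triisopropylsilyloxy)-2H-chromen-2-yl]-2-methoxy-3-(3-methylbut-2-enyl)phenyl}-2-methylbut-3-en-2-ol | COc1c(/C=C/C(C)(C)O)cc([C@@H]2C=C(O[Si](C)(C)C(C)(C)C)c3c(O[Si](C(C)C)(C(C)C)C(C)C)cc(O[Si](C(C)C)(C(C)C)C(C)C)cc3O2)cc1CC=C(C)C | intermediate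
19 | (2S)-5,7-dihydroxy-2-{3-[(E)-3-hydroxy-3-methylbut-1-enyl]-4-methoxy-5-(3-methylbut-2-enyl)phenyl}chroman-4-one | COc1c(/C=C/C(C)(C)O)cc([C@@H]2CC(=O)c3c(O)cc(O)cc3O2)cc1CC=C(C)C | target

## Step count and least certain steps

Total: 13 steps. Longest linear sequence: 12 steps (steps 1–7 and 9–13, from 1 to 19); step 8 is a one-step side branch.

Step 11 (key step). The most likely failure is slow ring closure: the enol ether is 1,1-disubstituted, electron-rich and flanked by two ortho oxygen substituents, and the product puts the C4 and C5 silyloxy groups in a peri relationship, so the catalyst may decompose before turnover. Dimerisation through the vinyl groups and ruthenium hydride induced migration of the allylic double bond are the competing processes. The fallback sets out from 10 and returns at 16, and closes ring C by acylation instead of metathesis. Under the conditions of step 9, 10 is coupled with 3,5-bis(triisopropylsilyloxy)phenol F1 (from phloroglucinol and chlorotriisopropylsilane) to give the (S)-allylic aryl ether F2. 9-Borabicyclo[3.3.1]nonane followed by NaOH/H2O2 hydroxylates only the monosubstituted alkene, to the primary alcohol F3. TEMPO with PhI(OAc)2 in aqueous acetonitrile oxidises this to the acid F4. Trifluoroacetic anhydride in CH2Cl2 at 0 °C, buffered with a hindered pyridine, then closes ring C by intramolecular Friedel–Crafts acylation at either of the two equivalent ortho positions to give the flavanone F5. TBSOTf and Et3N convert F5 into 16.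

Step 9. The most likely failure is low reactivity and reversible ionisation of the product: the chelated ortho-acyl aryloxide is a weak nucleophile and a good leaving group, which would give erosion of enantiomeric purity and leakage to the linear ether. The fallback sets out from 7 and returns at 14, and sets the stereocentre at a carbinol instead. Catalytic enantioselective addition of Zn(CH=CH2)2 to 7 in the presence of a chiral amino alcohol gives the (R)-allylic alcohol F6. A Mitsunobu reaction of F6 with 12 (PPh3, diisopropyl azodicarboxylate, toluene, −20 °C) forms the C–O bond with inversion and gives 14. The weak point to watch there is partial substitution with allylic transposition.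

Step 12. The most likely failures are loss of the silyl enol ether under the coupling conditions (hydrolysis, or palladium-mediated dehydrosilylation towards the flavone) and slow oxidative addition into the hindered, electron-rich aryl bromide. Ionisation of the allylic C2–O1 bond by zerovalent palladium is a lesser risk. The fallback sets out from 16 and returns at 18, and replaces the Heck reaction by a base-free Stille coupling: the stannane F7, (E)-2-methyl-4-(tributylstannyl)but-3-en-2-ol, made by hydrostannation of 2-methylbut-3-yn-2-ol with Bu3SnH, is coupled with 16 using Pd[P(t-Bu)3]2 in toluene at 60–80 °C. The alkene geometry is then fixed in the reagent.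

Step 13. The most likely failure is ring opening at the moment the C4 enolate is set free by fluoride (expulsion of O1, with loss of configuration at C2), together with sluggish cleavage of the hindered aryl silyl ethers under buffered conditions. The fallback sets out from 16 and returns at 19, and unmasks the ketone by protonation before the acid-sensitive side chain exists. Dilute aqueous HCl in THF at 0 °C hydrolyses the enol ether of 16 through protonation at C3 and gives the flavanone F5. The Heck reaction of step 12, run at 40–50 °C where the hindered amine should open a 5-silyloxyflavanone only slowly, gives the coupled bis-silyl flavanone F8. Bu4NF with AcOH then removes only the two aryl silyl ethers from F8 and gives 19.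

## Further compounds

F1 | step 11 | 3,5-bis(triisopropylsilyloxy)phenol | Oc1cc(O[Si](C(C)C)(C(C)C)C(C)C)cc(O[Si](C(C)C)(C(C)C)C(C)C)c1
F2 | step 11 | 1-bromo-5-{(1S)-1-[3,5-bis(triisopropylsilyloxy)phenoxy]prop-2-enyl}-2-methoxy-3-(3-methylbut-2-enyl)benzene | C=C[C@H](Oc1cc(O[Si](C(C)C)(C(C)C)C(C)C)cc(O[Si](C(C)C)(C(C)C)C(C)C)c1)c1cc(Br)c(OC)c(CC=C(C)C)c1
F3 | step 11 | (3S)-3-[3-bromo-4-methoxy-5-(3-methylbut-2-enyl)phenyl]-3-[3,5-bis(triisopropylsilyloxy)phenoxy]propan-1-ol | OCC[C@H](Oc1cc(O[Si](C(C)C)(C(C)C)C(C)C)cc(O[Si](C(C)C)(C(C)C)C(C)C)c1)c1cc(Br)c(OC)c(CC=C(C)C)c1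
F4 | step 11 | (3S)-3-[3-bromo-4-methoxy-5-(3-methylbut-2-enyl)phenyl]-3-[3,5-bis(triisopropylsilyloxy)phenoxy]propanoic acid | OC(=O)C[C@H](Oc1cc(O[Si](C(C)C)(C(C)C)C(C)C)cc(O[Si](C(C)C)(C(C)C)C(C)C)c1)c1cc(Br)c(OC)c(CC=C(C)C)c1
F5 | step 11 | (2S)-2-[3-bromo-4-methoxy-5-(3-methylbut-2-enyl)phenyl]-5,7-bis(triisopropylsilyloxy)chroman-4-one | COc1c(Br)cc([C@@H]2CC(=O)c3c(O[Si](C(C)C)(C(C)C)C(C)C)cc(O[Si](C(C)C)(C(C)C)C(C)C)cc3O2)cc1CC=C(C)C
F6 | step 9 | (1R)-1-[3-bromo-4-methoxy-5-(3-methylbut-2-enyl)phenyl]prop-2-en-1-ol | C=C[C@@H](O)c1cc(Br)c(OC)c(CC=C(C)C)c1
F7 | step 12 | (E)-2-methyl-4-(tributylstannyl)but-3-en-2-ol | CCCC[Sn](CCCC)(CCCC)/C=C/C(C)(C)O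
F8 | step 13 | (2S)-2-{3-[(E)-3-hydroxy-3-methylbut-1-enyl]-4-methoxy-5-(3-methylbut-2-enyl)phenyl}-5,7-bis(triisopropylsilyloxy)chroman-4-one | COc1c(/C=C/C(C)(C)O)cc([C@@H]2CC(=O)c3c(O[Si](C(C)C)(C(C)C)C(C)C)cc(O[Si](C(C)C)(C(C)C)C(C)C)cc3O2)cc1CC=C(C)C
A1 | alternative 1 | (3S)-3-(3-allyl-5-bromo-4-methoxyphenyl)-3-[3,5-bis(triisopropylsilyloxy)phenoxy]propanoic acid | COc1c(Br)cc([C@H](CC(=O)O)Oc2cc(O[Si](C(C)C)(C(C)C)C(C)C)cc(O[Si](C(C)C)(C(C)C)C(C)C)c2)cc1CC=C
A2 | alternative 1 | (2S)-2-(3-allyl-5-bromo-4-methoxyphenyl)-5,7-bis(triisopropylsilyloxy)chroman-4-one | COc1c(Br)cc([C@@H]2CC(=O)c3c(O[Si](C(C)C)(C(C)C)C(C)C)cc(O[Si](C(C)C)(C(C)C)C(C)C)cc3O2)cc1CC=C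
A3 | alternative 2 | methyl 4-{(2S)-2-[3-bromo-4-methoxy-5-(3-methylbut-2-enyl)phenyl]-4-oxo-3,4-dihydro-2H-pyran-6-yl}-3-oxobutanoate | COC(=O)CC(=O)CC1=CC(=O)C[C@@H](c2cc(Br)c(OC)c(CC=C(C)C)c2)O1
A4 | alternative 2 | (2S)-2-[3-bromo-4-methoxy-5-(3-methylbut-2-enyl)phenyl]-5,7-dihydroxychroman-4-one | COc1c(Br)cc([C@@H]2CC(=O)c3c(O)cc(O)cc3O2)cc1CC=C(C)C
A5 | alternative 3 | (1R,3S)-1-[2-bromo-4,6-bis(triisopropylsilyloxy)phenyl]-3-{3-[(E)-3-hydroxy-3-methylbut-1-enyl]-4-methoxy-5-(3-methylbut-2-enyl)phenyl}propane-1,3-diol | COc1c(/C=C/C(C)(C)O)cc([C@@H](O)C[C@@H](O)c2c(O[Si](C(C)C)(C(C)C)C(C)C)cc(O[Si](C(C)C)(C(C)C)C(C)C)cc2Br)cc1CC=C(C)C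
A6 | alternative 3 | (2S,4R)-2-{3-[(E)-3-hydroxy-3-methylbut-1-enyl]-4-methoxy-5-(3-methylbut-2-enyl)phenyl}-5,7-bis(triisopropylsilyloxy)chroman-4-ol | COc1c(/C=C/C(C)(C)O)cc([C@@H]2C[C@@H](O)c3c(O[Si](C(C)C)(C(C)C)C(C)C)cc(O[Si](C(C)C)(C(C)C)C(C)C)cc3O2)cc1CC=C(C)C
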